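**Retrosynthetic overview**
- The target is a butanoylphloroglucinol core (ring C) joined through two CH2 bridges to two isomeric O-methyl, C-methyl butanoylphloroglucinols: ring A has its OMe ortho to its ketone, ring B has its OMe para to its ketone. Both Ar–CH2–Ar bonds are cut last (Mannich salt → ortho-quinone methide → C-benzylation).
- Key disconnection: the two ArO–CH3 bonds. Both outer ketones are mono-methyl ethers of one common ketone, 1-(2,4,6-trihydroxy-3-methylphenyl)butan-1-one. The para oxygen is methylated classically (K2CO3/Me2SO4); the chelated, hindered ortho oxygen by a new chelation-directed copper-catalysed oxidative methylation.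
- The common ketone and the ring C ketone come from Friedel–Crafts butanoylation of 2-methylphloroglucinol and phloroglucinol.
- No ring is formed in the route; all three benzene rings are bought as phenols. Order of joining: ring A to ring C, then ring B.

Assumption: the target has no stereocentre or stereoaxis (it is achiral), so there is no configuration to set; 2-methylphloroglucinol is taken as a stock phenol.

**Route**

Step 1
Reactants: 1 2-methylbenzene-1,3,5-triol (2-methylphloroglucinol); 2 butanoyl chloride
Product: 3 1-(2,4,6-trihydroxy-3-methylphenyl)butan-1-one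
Conditions: AlCl3 (3.5 equiv), PhNO2–CH2Cl2, 0 °C → 45 °C; ice/2 M HCl
Reagents that add atoms: none
Why: Friedel–Crafts C-acylation of a phloroglucinol; the two free ring carbons of 1 are equivalent and the first, chelated acyl group deactivates the ring against a second acylation.

Step 2
Reactants: 3 1-(2,4,6-trihydroxy-3-methylphenyl)butan-1-one
Product: 4 1-(4,6-dihydroxy-2-methoxy-3-methylphenyl)butan-1-one (ring A ketone; OMe between the C-methyl and the butanoyl group)
Conditions: MeB(OH)2 (1.5 equiv, in portions), Cu(OAc)2 (20 mol%), 4,4'-di-tert-butyl-2,2'-bipyridine (20 mol%), 4 Å MS, dimethyl carbonate, dry air, 70 °C, no amine base; aq. EDTA/1 M HCl wash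
Reagents that add atoms: methylboronic acid, CB(O)O
Why: Proposed new method: a chelation-directed Chan–Lam O-methylation in which the ketone of 3 and its neighbouring phenoxide bind the bipyridine-ligated divalent copper as a six-membered O,O-chelate (expected mainly through O-2, because the 3-methyl group buttresses that hydroxyl against the carbonyl oxygen and leaves the propyl chain on the O-6 side), methyl passes from boron to copper, oxidation by a second divalent copper or air gives a trivalent methylcopper ketophenolate, and C–O reductive elimination places the methyl on the copper-bound O-2, while the more acidic but non-chelating 4-OH stays protonated and unbound because no amine base is present; the closest known reaction type is the copper-mediated Chan–Lam O-methylation of phenols with methylboronic acid, which by itself follows phenol acidity, together with chelate-steered site selection in Chan–Lam couplings.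

Step 3
Reactants: 3 1-(2,4,6-trihydroxy-3-methylphenyl)butan-1-one
Product: 5 1-(2,6-dihydroxy-4-methoxy-3-methylphenyl)butan-1-one (aspidinol; ring B ketone)
Conditions: Me2SO4 (1.0 equiv), K2CO3 (1.0 equiv), acetone, rt
Reagents that add atoms: dimethyl sulfate, COS(=O)(=O)OC
Why: Williamson-type O-methylation of the mono-anion; the 4-OH para to the ketone is the most acidic hydroxyl and the only one the carbonyl cannot tie up in a hydrogen-bonded chelate, so one equivalent of base and Me2SO4 methylates it selectively (the standard para-selective etherification of acylphloroglucinols).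

Step 4
Reactants: 6 benzene-1,3,5-triol (phloroglucinol); 2 butanoyl chloride
Product: 7 1-(2,4,6-trihydroxyphenyl)butan-1-one (ring C ketone)
Conditions: AlCl3 (3.5 equiv), PhNO2–CH2Cl2, 0 °C → 45 °C; ice/2 M HCl
Reagents that add atoms: none
Why: Friedel–Crafts mono-C-acylation of phloroglucinol; all three ring positions are equivalent and the product is deactivated toward a second acylation.

Step 5
Reactants: 4 1-(4,6-dihydroxy-2-methoxy-3-methylphenyl)butan-1-one; 7 1-(2,4,6-trihydroxyphenyl)butan-1-one
Product: 9 1-[3-(3-butanoyl-2,4,6-trihydroxybenzyl)-2,4-dihydroxy-6-methoxy-5-methylphenyl]butan-1-one, via Mannich hydroiodide 8 (not isolated)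
Conditions: [Me2N=CH2]I (1.0 equiv), MeCN, rt; then 7 (4 equiv), NaHCO3 (1.1 equiv), MeCN–H2O, 50 °C
Reagents that add atoms: N,N-dimethylmethyleneiminium iodide (Eschenmoser's salt), C=[N+](C)C.[I-]
Why: Mannich aminomethylation at the only free ring carbon of 4, then mild base makes salt 8 lose dimethylamine to an ortho-quinone methide that the excess phloroglucinol 7 captures at carbon (Mannich-base/ortho-quinone methide Friedel–Crafts benzylation); 8 has no free ring carbon and cannot self-condense, and the four-fold excess of 7 holds back double benzylation.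

Step 6
Reactants: 5 1-(2,6-dihydroxy-4-methoxy-3-methylphenyl)butan-1-one; 9 1-[3-(3-butanoyl-2,4,6-trihydroxybenzyl)-2,4-dihydroxy-6-methoxy-5-methylphenyl]butan-1-one
Product: 11 1-[3-(3-butanoyl-2,4-dihydroxy-6-methoxy-5-methylbenzyl)-5-(3-butanoyl-2,6-dihydroxy-4-methoxy-5-methylbenzyl)-2,4,6-trihydroxyphenyl]butan-1-one, via Mannich hydroiodide 10 (not isolated)
Conditions: [Me2N=CH2]I (1.0 equiv on 5), MeCN, rt; then 9 (0.85 equiv), NaHCO3 (1.1 equiv), MeCN–H2O, 50 °C
Reagents that add atoms: N,N-dimethylmethyleneiminium iodide (Eschenmoser's salt), C=[N+](C)C.[I-]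
Why: Mannich aminomethylation at the single free ring carbon of 5 (between OMe and OH), then base-triggered quinone methide formation and C-benzylation of the one remaining free ring carbon of 9 (Mannich-base/ortho-quinone methide Friedel–Crafts benzylation), which gives the unsymmetrical trimer without statistical mixing.

**Compound list**

1 | 2-methylbenzene-1,3,5-triol (2-methylphloroglucinol) | Cc1c(O)cc(O)cc1O | starting material
2 | butanoyl chloride | CCCC(=O)Cl | starting material
3 | 1-(2,4,6-trihydroxy-3-methylphenyl)butan-1-one | CCCC(=O)c1c(O)cc(O)c(C)c1O | intermediate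
4 | 1-(4,6-dihydroxy-2-methoxy-3-methylphenyl)butan-1-one (ring A ketone) | CCCC(=O)c1c(O)cc(O)c(C)c1OC | intermediate
5 | 1-(2,6-dihydroxy-4-methoxy-3-methylphenyl)butan-1-one (aspidinol, ring B ketone) | CCCC(=O)c1c(O)cc(OC)c(C)c1O | intermediate
6 | benzene-1,3,5-triol (phloroglucinol) | Oc1cc(O)cc(O)c1 | starting material
7 | 1-(2,4,6-trihydroxyphenyl)butan-1-one (ring C ketone) | CCCC(=O)c1c(O)cc(O)cc1O | intermediate
8 | 1-{3-[(dimethylamino)methyl]-2,4-dihydroxy-6-methoxy-5-methylphenyl}butan-1-one hydroiodide (Mannich hydroiodide of 4, CH2N between the two hydroxyls) | CCCC(=O)c1c(O)c(C[NH+](C)C)c(O)c(C)c1OC.[I-] | intermediate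
9 | 1-[3-(3-butanoyl-2,4,6-trihydroxybenzyl)-2,4-dihydroxy-6-methoxy-5-methylphenyl]butan-1-one (ring A–CH2–ring C dimer) | CCCC(=O)c1c(O)c(Cc2c(O)cc(O)c(C(=O)CCC)c2O)c(O)c(C)c1OC | intermediate
10 | 1-{3-[(dimethylamino)methyl]-2,6-dihydroxy-4-methoxy-5-methylphenyl}butan-1-one hydroiodide (Mannich hydroiodide of 5, CH2N between OH and OMe) | CCCC(=O)c1c(O)c(C[NH+](C)C)c(OC)c(C)c1O.[I-] | intermediate
11 | 1-[3-(3-butanoyl-2,4-dihydroxy-6-methoxy-5-methylbenzyl)-5-(3-butanoyl-2,6-dihydroxy-4-methoxy-5-methylbenzyl)-2,4,6-trihydroxyphenyl]butan-1-one (CNP0171986.0, achiral) | CCCC(=O)c1c(O)c(Cc2c(O)c(C)c(OC)c(C(=O)CCC)c2O)c(O)c(Cc2c(O)c(C(=O)CCC)c(O)c(C)c2OC)c1O | target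

**Step count and risks**

Total steps: 6. Longest linear sequence: 4 steps (1 → 3 → 4 → 9 → 11).

Steps most likely to fail:

1. Step 2 (the proposed new chelation-directed methylation). Possible failures are methylation at O-6 instead of O-2, a second methylation of 4 through its remaining chelate, oxidative coupling at the free ring carbon, or no turnover of the chelated copper. Any 4-O-methylated by-product is 5, which the route needs anyway, and the reaction should be stopped at partial conversion with 3 recycled. Fallback with known chemistry, setting out from 3 and coming back at 4: TsCl (2.1 equiv)/K2CO3 in acetone sulfonylates the two unhindered hydroxyls and gives 1-[2-hydroxy-3-methyl-4,6-bis(tosyloxy)phenyl]butan-1-one F1. Me2SO4/K2CO3 in refluxing acetone then methylates the one remaining, buttressed hydroxyl to 1-[2-methoxy-3-methyl-4,6-bis(tosyloxy)phenyl]butan-1-one F2. KOH in MeOH–H2O at reflux cleaves both sulfonates and returns 4.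

2. Step 5 (first bridge). Possible failures are double benzylation of 7, sluggish quinone methide release from 8, or retro-benzylation scrambling of the bridge on warming. Fallback that inverts order and polarity, setting out from 5 and 7 and coming back at 11 (9 is bypassed): salt 10, made from 5 as in step 6, is warmed with 7 (4 equiv) and NaHCO3 to give the ring B–ring C dimer 1-[3-(3-butanoyl-2,4,6-trihydroxybenzyl)-2,6-dihydroxy-4-methoxy-5-methylphenyl]butan-1-one F3. Its single free ring carbon is aminomethylated with Eschenmoser's salt to 1-[3-({3-butanoyl-5-[(dimethylamino)methyl]-2,4,6-trihydroxyphenyl}methyl)-2,6-dihydroxy-4-methoxy-5-methylphenyl]butan-1-one hydroiodide F4. This is warmed with 4 and NaHCO3, so that ring A enters as the carbon nucleophile and gives 11.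

3. Step 6 (second bridge). Salt 10 may release its quinone methide slowly, because one flanking oxygen is a methyl ether and the other is locked in the ketone chelate, and prolonged warming can scramble the bridges of 9 and 11. Fallback that reverses the polarity, setting out from 9 and coming back at 11: 9 is aminomethylated at its single free ring carbon with Eschenmoser's salt in MeCN to 1-[3-({3-butanoyl-5-[(dimethylamino)methyl]-2,4,6-trihydroxyphenyl}methyl)-2,4-dihydroxy-6-methoxy-5-methylphenyl]butan-1-one hydroiodide F5. This is warmed with 5 and NaHCO3 in MeCN–H2O, so that ring B enters as the carbon nucleophile and gives 11.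

**Further compounds**

F1 | step 2 | 1-[2-hydroxy-3-methyl-4,6-bis(tosyloxy)phenyl]butan-1-one | CCCC(=O)c1c(OS(=O)(=O)c2ccc(C)cc2)cc(OS(=O)(=O)c2ccc(C)cc2)c(C)c1O
F2 | step 2 | 1-[2-methoxy-3-methyl-4,6-bis(tosyloxy)phenyl]butan-1-one | CCCC(=O)c1c(OS(=O)(=O)c2ccc(C)cc2)cc(OS(=O)(=O)c2ccc(C)cc2)c(C)c1OC
F3 | step 5 | 1-[3-(3-butanoyl-2,4,6-trihydroxybenzyl)-2,6-dihydroxy-4-methoxy-5-methylphenyl]butan-1-one | CCCC(=O)c1c(O)c(Cc2c(O)cc(O)c(C(=O)CCC)c2O)c(OC)c(C)c1O
F4 | step 5 | 1-[3-({3-butanoyl-5-[(dimethylamino)methyl]-2,4,6-trihydroxyphenyl}methyl)-2,6-dihydroxy-4-methoxy-5-methylphenyl]butan-1-one hydroiodide | CCCC(=O)c1c(O)c(Cc2c(O)c(C[NH+](C)C)c(O)c(C(=O)CCC)c2O)c(OC)c(C)c1O.[I-]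
F5 | step 6 | 1-[3-({3-butanoyl-5-[(dimethylamino)methyl]-2,4,6-trihydroxyphenyl}methyl)-2,4-dihydroxy-6-methoxy-5-methylphenyl]butan-1-one hydroiodide | CCCC(=O)c1c(O)c(Cc2c(O)c(C[NH+](C)C)c(O)c(C(=O)CCC)c2O)c(O)c(C)c1OC.[I-]
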